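The route rests on cutting C10–C20, the bond that joins the oxymethylene of the 7,20-δ-lactone to the spiro quaternary carbon C10. The step exploits that C10 is at once the β-carbon of the C6 carbonyl of the 6,19-γ-lactone and 1,6-related to C20 through O–C7–C8–C9. An acyloxymethyl radical (C20) on the C7 carboxyl therefore closes onto a C5=C10 unsaturated lactone. In one operation this makes the δ-lactone, quaternary C10 and C5. Its precursor is an open (Z)-dienoate with only the C4 and C13 stereocentres. Afterwards a SmI2 cascade folds rings C and D onto the new spirolactone.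

Key step: step 15

Remark: ent-kaurane numbering (C1–C20) is used for all intermediates. In the usual drawing C19 and C20 are α, and C18, H5 and H9 are β. The CIP descriptor of C13 changes along the route only because substituent priorities change.

Step 1
Reactants: 1 3-methylcyclohex-2-en-1-one; 2 (chloromethyl)dimethyl(phenyl)silane
Product: 4 (R)-3-{[dimethyl(phenyl)silyl]methyl}-3-methylcyclohexan-1-one, via {[dimethyl(phenyl)silyl]methyl}magnesium chloride 3 (not isolated)
Conditions: 2, Mg, Et2O, reflux; then 1, Cu(OTf)2 (3 mol %), chiral hydroxyalkyl-imidazolinium (NHC) salt (4 mol %), Et2O, −30 °C; aq NH4Cl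
Reagents that add atoms: none
Why: Copper/NHC-catalysed asymmetric conjugate addition of a β-branched primary Grignard reagent to a β-substituted cyclohexenone, with the ligand enantiomer chosen so that the masked hydroxymethyl group (C19) reaches the enone face that gives (R)-C4.

Step 2
Reactants: 4 (R)-3-{[dimethyl(phenyl)silyl]methyl}-3-methylcyclohexan-1-one
Product: 6 (R)-3-(hydroxymethyl)-3-methylcyclohexan-1-one, via (R)-3-{[fluoro(dimethyl)silyl]methyl}-3-methylcyclohexan-1-one 5 (not isolated)
Conditions: HBF4·OEt2, CH2Cl2, 0 °C to rt; then KF, KHCO3, 30 % H2O2, THF/MeOH, rt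
Reagents that add atoms: hydrogen peroxide (OO)
Why: Fleming–Tamao oxidation, in which protodesilylation of the phenyl group gives the fluorosilane and its C–Si bond is then oxidised without touching quaternary C4 or the ketone.

Step 3
Reactants: 6 (R)-3-(hydroxymethyl)-3-methylcyclohexan-1-one
Product: 8 (3aR)-3a-methylhexahydro-2-benzofuran-1,7-dione (β-keto lactone, C5 enolisable), via [(1R)-1-methyl-3-oxocyclohexyl]methyl 1H-imidazole-1-carboxylate 7 (not isolated)
Conditions: CDI, THF, rt; then NaH (3 equiv), THF, 0 to 50 °C; 1 M HCl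
Reagents that add atoms: 1,1'-carbonyldiimidazole (O=C(n1ccnc1)n1ccnc1)
Why: O-acylation followed by an intramolecular Claisen-type C-acylation (5-exo-trig), where under equilibrating conditions only the C5 enolate can reach the tethered carbonyl (C6) and the stabilised β-dicarbonyl enolate drives the closure.

Step 4
Reactants: 8 (3aR)-3a-methylhexahydro-2-benzofuran-1,7-dione
Product: 9 (3aR)-3a-methyl-1-oxo-1,3,3a,4,5,6-hexahydro-2-benzofuran-7-yl trifluoromethanesulfonate
Conditions: Tf2O, iPr2NEt, CH2Cl2, −78 °C
Reagents that add atoms: trifluoromethanesulfonic anhydride (O=S(=O)(OS(=O)(=O)C(F)(F)F)C(F)(F)F)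
Why: Enol triflation of a β-keto lactone on the ketone oxygen fixes the tetrasubstituted C5=C10 double bond and touches no stereocentre.

Step 5
Reactants: 9 (3aR)-3a-methyl-1-oxo-1,3,3a,4,5,6-hexahydro-2-benzofuran-7-yl trifluoromethanesulfonate
Product: 10 (3aR)-3a-methyl-1-oxo-1,3,3a,4,5,6-hexahydro-2-benzofuran-7-carbaldehyde
Conditions: Pd(OAc)2 (5 mol %), dppp, CO (1 atm), Et3SiH, Et3N, DMF, 70 °C
Reagents that add atoms: carbon monoxide ([C-]#[O+])
Why: Palladium-catalysed reductive carbonylation (formylation) of an enol triflate installs C9 as the aldehyde on C10.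

Step 6
Reactants: 11 (S)-epichlorohydrin; 12 dimethyl malonate
Product: 13 methyl (1R,5S)-2-oxo-3-oxabicyclo[3.1.0]hexane-1-carboxylate
Conditions: NaOMe, MeOH, reflux
Reagents that add atoms: none
Why: Malonate/epichlorohydrin domino (epoxide opening, epoxide re-formation, 3-exo-tet cyclopropanation with one clean inversion, lactonisation) carries the chiral-pool stereocentre into C13.

Step 7
Reactants: 13 methyl (1R,5S)-2-oxo-3-oxabicyclo[3.1.0]hexane-1-carboxylate
Product: 14 methyl (4S)-2-oxo-4-(prop-2-en-1-yl)oxolane-3-carboxylate (C3 epimers)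
Conditions: vinylmagnesium bromide, CuI (20 mol %), THF, −30 °C; aq NH4Cl
Reagents that add atoms: vinylmagnesium bromide (C=C[Mg]Br)
Why: Copper-catalysed homoconjugate addition opens the doubly activated cyclopropane at its CH2 carbon, so the allyl arm (C12, C11) forms and C13 is not touched.

Step 8
Reactants: 14 methyl (4S)-2-oxo-4-(prop-2-en-1-yl)oxolane-3-carboxylate
Product: 15 (4S)-4-(prop-2-en-1-yl)oxolan-2-one
Conditions: LiCl, H2O, DMSO, 140 °C
Reagents that add atoms: none
Why: Krapcho demethoxycarbonylation removes the activating ester, and C13 is not an enolisable position.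

Step 9
Reactants: 15 (4S)-4-(prop-2-en-1-yl)oxolan-2-one
Product: 17 methyl (3S)-3-(iodomethyl)hex-5-enoate, via trimethylsilyl (3S)-3-(iodomethyl)hex-5-enoate 16 (not isolated)
Conditions: TMSI, CH2Cl2, 0 °C to rt; then MeOH, 0 °C
Reagents that add atoms: iodotrimethylsilane (C[Si](C)(C)I); methanol (CO)
Why: Silyl iodide ring opening of the γ-lactone by SN2 attack of iodide at the O–CH2 carbon (C14), followed by methanolysis of the silyl ester, differentiates the C14 and C15 termini without touching C13.

Step 10
Reactants: 18 tert-butyl 2-hydroxyacetate; 19 bromoacetyl bromide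
Product: 20 tert-butyl 2-[(2-bromoacetyl)oxy]acetate
Conditions: pyridine, CH2Cl2, 0 °C
Reagents that add atoms: none
Why: Simple O-acylation of a primary alcohol with an acid bromide places the future C20 methylene on the oxygen of the future C7 carboxyl.

Step 11
Reactants: 20 tert-butyl 2-[(2-bromoacetyl)oxy]acetate; 21 diphenyl phosphite
Product: 22 tert-butyl 2-{[2-(diphenoxyphosphoryl)acetyl]oxy}acetate
Conditions: NaH, THF, 0 °C to rt
Reagents that add atoms: none
Why: Michaelis–Becker alkylation of sodium diphenyl phosphite with an α-bromo ester gives an Ando-type diaryl phosphonoacetate.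

Step 12
Reactants: 22 tert-butyl 2-{[2-(diphenoxyphosphoryl)acetyl]oxy}acetate; 17 methyl (3S)-3-(iodomethyl)hex-5-enoate
Product: 23 2-(tert-butoxy)-2-oxoethyl (4S)-2-(diphenoxyphosphoryl)-4-(2-methoxy-2-oxoethyl)hept-6-enoate (C2 epimers)
Conditions: NaH, DMF, 0 to 50 °C
Reagents that add atoms: none
Why: SN2 alkylation of the stabilised phosphonoacetate anion with the primary iodide forms C8–C14, and the anion is too weak a base to enolise the methyl ester.

Step 13
Reactants: 23 2-(tert-butoxy)-2-oxoethyl (4S)-2-(diphenoxyphosphoryl)-4-(2-methoxy-2-oxoethyl)hept-6-enoate; 10 (3aR)-3a-methyl-1-oxo-1,3,3a,4,5,6-hexahydro-2-benzofuran-7-carbaldehyde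
Product: 24 2-(tert-butoxy)-2-oxoethyl (2Z,4R)-4-(2-methoxy-2-oxoethyl)-2-{[(3aR)-3a-methyl-1-oxo-1,3,3a,4,5,6-hexahydro-2-benzofuran-7-yl]methylidene}hept-6-enoate
Conditions: NaH, THF, −78 to 0 °C
Reagents that add atoms: none
Why: Ando-type Z-selective Horner–Wadsworth–Emmons olefination, in which the electron-poor diaryl phosphonate collapses irreversibly through the syn adduct and places C7 cis to C10 on C8=C9.

Step 14
Reactants: 24 the (Z)-dienoate tert-butyl ester
Product: 25 {[(2Z,4R)-4-(2-methoxy-2-oxoethyl)-2-{[(3aR)-3a-methyl-1-oxo-1,3,3a,4,5,6-hexahydro-2-benzofuran-7-yl]methylidene}hept-6-enoyl]oxy}acetic acid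
Conditions: TFA/CH2Cl2 (1:4), 0 °C to rt
Reagents that add atoms: none
Why: Acidolysis of the tert-butyl ester (loss of isobutene) leaves the methyl ester, the lactone and all three alkenes untouched.

Step 15
Reactants: 25 the (Z)-dienoate acyloxyacetic acid
Product: 27 spiro bis-lactone: 8,9-unsaturated 7,20-δ-lactone spiro-fused at C10 to ring A with its cis-fused 6,19-γ-lactone (C20 α and syn to C19, H5 β), C8 bearing CH2–CH(allyl)(CH2CO2Me), via the acyloxymethyl (C20) radical 26 (not isolated)
Conditions: Ir[dF(CF3)ppy]2(dtbbpy)PF6 (2 mol %), Cs2CO3 (1.1 equiv), degassed DMSO (2 mM), 450 nm LEDs, 30 °C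
Reagents that add atoms: none
Why: The excited Ir(III) catalyst oxidises the caesium carboxylate of 25, and loss of CO2 gives the nucleophilic acyloxymethyl radical 26 (C20); this adds to C10, the β-carbon of the C5=C10–C6(=O) unsaturated γ-lactone, and the tertiary α-lactone radical at C5 is reduced by Ir(II) to the enolate and protonated, so the step is redox-neutral. The closest known reaction types are the photoredox decarboxylative Giese addition of α-oxy acids and the lactone-forming cyclisation of alkenoyloxymethyl radicals made from halomethyl esters. The one ring closed is the six-membered 7,20-lactone (C20–O–C7–C8=C9–C10), by 6-exo-trig attack on C10=C5 with the (Z)-C8=C9 bond holding C7 and C10 cis; 5-endo attack at C9 and 7-endo attack at C5 are out of reach because the crowded diene is twisted out of conjugation. C10 is set by C4, since the pseudo-axial C18 methyl group shields the β-face of the ring-A half-chair and C20 therefore arrives on the α-face, syn to C19. C5 is set by protonation (or carbonate-mediated equilibration) on the β-face, away from the axial C19 and C20 methylenes, which gives the cis-fused γ-lactone. Ring closure must outrun hydrogen abstraction by the unreactive s-Z ester rotamer, and this is secured by the absence of a good H-donor, high dilution, the polarity match and the cis-alkene tether (E/Z scrambling by energy transfer is harmless because only the Z isomer can close).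

Step 16
Reactants: 27 the spiro bis-lactone
Product: 28 C11 aldehyde of 27 (the allyl arm shortened to CH2–CHO)
Conditions: O3, CH2Cl2, −78 °C (Sudan III end point); Me2S, −78 °C to rt
Reagents that add atoms: ozone ([O-][O+]=O)
Why: Chemoselective ozonolysis, because the electron-rich monosubstituted alkene reacts far faster than the electron-poor trisubstituted C8=C9 bond of the lactone.

Step 17
Reactants: 28 the C11 aldehyde
Product: 30 17-nor-ludongnin A (C15 ketone, C16 methylene, 11-OH, both lactones), via the ring-C-closed samarium(III) C11-alkoxide/C7,C8-lactone enolate (drawn as the dianion) 29 (not isolated)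
Conditions: SmI2 (3 equiv, 0.1 M in THF), anhydrous LiBr, THF (5 mM), −78 to 23 °C, no proton source; then pH 7 buffer/Rochelle salt
Reagents that add atoms: none
Why: Proposed new method: SmI2 reduces the C11 aldehyde to a ketyl that adds to C9 of the unsaturated δ-lactone from the face syn to C1 (anti to the bulkier C5 branch of spiro C10), through a chair with the C13 arm equatorial and the samarium-bound oxygen chelated to the lactone carbonyl, which sets C9 and C11; a second electron gives the regiodefined Sm(III) lactone enolate 29, and this closes ring D by Dieckmann-type acylation on the C15 methyl ester, possible only on the face syn to H9 and to the C13 arm, which sets C8, while the enolate state protects C7 from the C11 alkoxide until the bicyclo[3.2.1]octane is locked; the closest known reaction types are the SmI2 ketyl–olefin/aldol cascade on unsaturated lactones and the tandem conjugate addition–Dieckmann condensation, and the new element is acylation of a Sm(III) enolate by an ester.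

Step 18
Reactants: 30 17-nor-ludongnin A
Product: 32 ludongnin A, via the C16 (N-methylanilino)methyl Mannich base 31 (not isolated)
Conditions: paraformaldehyde, N-methylanilinium trifluoroacetate, THF, reflux
Reagents that add atoms: formaldehyde, as paraformaldehyde (C=O)
Why: Mannich-type α-methylenation (condensation then β-elimination), in which C16 is the only enolisable position of the C15 ketone because C8 is a quaternary bridgehead, and the mildly acidic medium tolerates the free C11 hydroxyl and both lactones.

Compound list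
1 | 3-methylcyclohex-2-en-1-one | CC1=CC(=O)CCC1 | starting material
2 | (chloromethyl)dimethyl(phenyl)silane | C[Si](C)(CCl)c1ccccc1 | starting material
3 | {[dimethyl(phenyl)silyl]methyl}magnesium chloride | C[Si](C)(C[Mg]Cl)c1ccccc1 | intermediate
4 | (R)-3-{[dimethyl(phenyl)silyl]methyl}-3-methylcyclohexan-1-one | O=C1CCC[C@@](C)(C[Si](C)(C)c2ccccc2)C1 | intermediate
5 | (R)-3-{[fluoro(dimethyl)silyl]methyl}-3-methylcyclohexan-1-one | O=C1CCC[C@@](C)(C[Si](C)(C)F)C1 | intermediate
6 | (R)-3-(hydroxymethyl)-3-methylcyclohexan-1-one | O=C1CCC[C@@](C)(CO)C1 | intermediate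
7 | [(1R)-1-methyl-3-oxocyclohexyl]methyl 1H-imidazole-1-carboxylate | O=C1CCC[C@@](C)(COC(=O)n2ccnc2)C1 | intermediate
8 | (3aR)-3a-methylhexahydro-2-benzofuran-1,7-dione | O=C1CCC[C@@]2(C)COC(=O)C12 | intermediate
9 | (3aR)-3a-methyl-1-oxo-1,3,3a,4,5,6-hexahydro-2-benzofuran-7-yl trifluoromethanesulfonate | O=C1OC[C@]2(C)CCCC(OS(=O)(=O)C(F)(F)F)=C12 | intermediate
10 | (3aR)-3a-methyl-1-oxo-1,3,3a,4,5,6-hexahydro-2-benzofuran-7-carbaldehyde | O=CC1=C2C(=O)OC[C@]2(C)CCC1 | intermediate
11 | (S)-epichlorohydrin | ClC[C@@H]1CO1 | starting material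
12 | dimethyl malonate | COC(=O)CC(=O)OC | starting material
13 | methyl (1R,5S)-2-oxo-3-oxabicyclo[3.1.0]hexane-1-carboxylate | COC(=O)[C@@]12C[C@@H]1COC2=O | intermediate
14 | methyl (4S)-2-oxo-4-(prop-2-en-1-yl)oxolane-3-carboxylate | COC(=O)C1C(=O)OC[C@H]1CC=C | intermediate
15 | (4S)-4-(prop-2-en-1-yl)oxolan-2-one | C=CC[C@H]1CC(=O)OC1 | intermediate
16 | trimethylsilyl (3S)-3-(iodomethyl)hex-5-enoate | C=CC[C@H](CI)CC(=O)O[Si](C)(C)C | intermediate
17 | methyl (3S)-3-(iodomethyl)hex-5-enoate | C=CC[C@H](CI)CC(=O)OC | intermediate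
18 | tert-butyl 2-hydroxyacetate | CC(C)(C)OC(=O)CO | starting material
19 | bromoacetyl bromide | O=C(Br)CBr | starting material
20 | tert-butyl 2-[(2-bromoacetyl)oxy]acetate | CC(C)(C)OC(=O)COC(=O)CBr | intermediate
21 | diphenyl phosphite | O=[PH](Oc1ccccc1)Oc1ccccc1 | starting material
22 | tert-butyl 2-{[2-(diphenoxyphosphoryl)acetyl]oxy}acetate | CC(C)(C)OC(=O)COC(=O)CP(=O)(Oc1ccccc1)Oc1ccccc1 | intermediate
23 | 2-(tert-butoxy)-2-oxoethyl (4S)-2-(diphenoxyphosphoryl)-4-(2-methoxy-2-oxoethyl)hept-6-enoate | CC(C)(C)OC(=O)COC(=O)C(C[C@@H](CC=C)CC(=O)OC)P(=O)(Oc1ccccc1)Oc1ccccc1 | intermediate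
24 | (Z)-dienoate tert-butyl ester (C7 cis to C10 on C8=C9; C5=C10 unsaturated 6,19-lactone) | CC(C)(C)OC(=O)COC(=O)/C(C[C@@H](CC=C)CC(=O)OC)=C\C1=C2C(=O)OC[C@]2(C)CCC1 | intermediate
25 | (Z)-dienoate acyloxyacetic acid | OC(=O)COC(=O)/C(C[C@@H](CC=C)CC(=O)OC)=C\C1=C2C(=O)OC[C@]2(C)CCC1 | intermediate
26 | acyloxymethyl (C20) radical | [CH2]OC(=O)/C(C[C@@H](CC=C)CC(=O)OC)=C\C1=C2C(=O)OC[C@]2(C)CCC1 | intermediate
27 | spiro bis-lactone (C20 α, H5 β, 8,9-ene) | O=C1OC[C@]2(CCC[C@@]3(C)COC(=O)[C@H]32)C=C1C[C@@H](CC=C)CC(=O)OC | intermediate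
28 | C11 aldehyde of the spiro bis-lactone | O=C1OC[C@]2(CCC[C@@]3(C)COC(=O)[C@H]32)C=C1C[C@@H](CC=O)CC(=O)OC | intermediate
29 | ring-C-closed samarium(III) alkoxide/lactone enolate, drawn as the dianion | COC(=O)C[C@@H]1C[C@@H]([O-])[C@@H]2C(=C([O-])OC[C@]24CCC[C@@]3(C)COC(=O)[C@H]34)C1 | intermediate
30 | 17-nor-ludongnin A (C16 methylene) | C1C(=O)[C@]23C[C@H]1C[C@@H](O)[C@H]2[C@@]1(CCC[C@@]2(C)COC(=O)[C@H]21)COC3=O | intermediate
31 | C16 (N-methylanilino)methyl Mannich base (C16 epimers) | CN(c1ccccc1)CC1C(=O)[C@]23C[C@H]1C[C@@H](O)[C@H]2[C@@]1(CCC[C@@]2(C)COC(=O)[C@H]21)COC3=O | intermediate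
32 | ludongnin A | C=C1C(=O)[C@]23C[C@H]1C[C@@H](O)[C@H]2[C@@]1(CCC[C@@]2(C)COC(=O)[C@H]21)COC3=O | target

Total step count: 18. Longest linear sequence: 11 steps (steps 6–9 and 12–18; the ring-A branch, steps 1–5 and 13–18, is equally long).

Steps most likely to fail

1. Step 17. The samarium enolate may be quenched by proton transfer from the ester arm or from adventitious acid before it acylates. The C11 alkoxide could then translactonise onto C7.
   - The fallback separates the two events and sets out from 28.
   - The ketyl–olefin closure alone is run with SmI2 in THF at −78 °C in the presence of TMSCl. This traps both oxygen anions and should give the 11-O-trimethylsilyl ring-C-closed trimethylsilyl ketene acetal F1.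
   - The ketene acetal is then unmasked regiospecifically with TASF in THF (−78 to 0 °C). The metal-free C8 enolate should close onto the C15 ester to give the 11-O-trimethylsilyl ether of the nor-ketone F2.
   - Mild acid (citric acid, MeOH) removes the silyl ether, and the route is rejoined at 30.

2. Step 15. The open radical may abstract hydrogen or be lost by back-electron transfer, because the s-Z ester rotamer closes slowly. Facial discrimination at C10 by the C18 methyl group alone may also be insufficient.
   - The fallback moves the same bond formation to the end, onto a rigid scaffold, and sets out from 24.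
   - Chemoselective ozonolysis should give the open-chain dienoate aldehyde F3.
   - The SmI2 ketyl–olefin/acylation cascade, now steered by C13 alone, should give the bicyclo[3.2.1]octane bridgehead β-keto ester carrying the ring-A unsaturated lactone on C9, F4.
   - TFA then frees the bridgehead acyloxyacetic acid F5.
   - In F5 the quaternary bridgehead C8 and allylic 1,3-strain (H9 eclipsing C5=C10) hold the ester over the α-face of C10. This matches the bias from C18, and the decarboxylative 6-exo-trig closure returns to the route at 30.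

3. Step 13. Z selectivity may erode and addition may be slow, since the phosphonate is α-branched and the enal is hindered.

Further compounds
F1 | step 17 | 11-O-trimethylsilyl ring-C-closed trimethylsilyl ketene acetal | COC(=O)C[C@@H]1C[C@@H](O[Si](C)(C)C)[C@@H]2C(=C(O[Si](C)(C)C)OC[C@]24CCC[C@@]3(C)COC(=O)[C@H]34)C1
F2 | step 17 | 11-O-trimethylsilyl ether of 17-nor-ludongnin A | C1C(=O)[C@]23C[C@H]1C[C@@H](O[Si](C)(C)C)[C@H]2[C@@]1(CCC[C@@]2(C)COC(=O)[C@H]21)COC3=O
F3 | step 15 | open-chain (Z)-dienoate C11 aldehyde, tert-butyl ester | CC(C)(C)OC(=O)COC(=O)/C(C[C@@H](CC=O)CC(=O)OC)=C\C1=C2C(=O)OC[C@]2(C)CCC1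
F4 | step 15 | bicyclo[3.2.1]octane bridgehead β-keto ester (tert-butoxycarbonylmethyl ester) with the ring-A unsaturated lactone on C9 | C1C(=O)[C@]2(C(=O)OCC(=O)OC(C)(C)C)C[C@H]1C[C@@H](O)[C@H]2C1=C2C(=O)OC[C@]2(C)CCC1
F5 | step 15 | bridgehead acyloxyacetic acid | C1C(=O)[C@]2(C(=O)OCC(=O)O)C[C@H]1C[C@@H](O)[C@H]2C1=C2C(=O)OC[C@]2(C)CCC1
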